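**Retrosynthetic overview**
- The target ⇐ its deca-O-benzyl ether ⇐ one-pot annulation of a 2-fluoro-diarylmethane with 4-(benzyloxy)benzaldehyde, which forms O1–C7a and C2–C3 of the central dihydrobenzofuran.
- Enabling feature: in the central dihydrobenzofuran, C3 is a diarylmethine (between the benzo ring and the 7-hydroxybenzofuran-5-yl ring), C2 carries O1 and a 4-hydroxyphenyl group (aldehyde oxidation level), and O1 sits on arene carbon C7a, ortho to C3a. A benzylic carbanion/aldehyde addition followed by SNAr at a C7a–F bond therefore closes the ring.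
- The diarylmethane comes from a Suzuki coupling of an east aryl bromide (carrying the oxolane) with a west benzylboronate (carrying the outer dihydrobenzofuran).
- East: oxolane C3/C4 from an iridium/isothiourea allylic alkylation, C2/C5 from aryl Grignard additions and cyclodehydration. West: outer dihydrobenzofuran by enantioselective rhodium-carbene C–H insertion.
- Ring order: outer dihydrobenzofuran and oxolane (separate branches), then the central dihydrobenzofuran last.

Key step: step 23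

Assumption: for each chiral-catalyst step the drawn configuration is the one expected from the named catalyst enantiomers; should the first run show the opposite sense of induction, the mirror-image catalyst is used and nothing else changes.

**East branch: aryl acetic ester**

Step 1
Reactants: 1 3-bromo-5-fluorophenol
Product: 2 1-(benzyloxy)-3-bromo-5-fluorobenzene
Conditions: BnBr (1.1 equiv), K2CO3, DMF, rt
Reagents that add atoms: benzyl bromide, BrCc1ccccc1
Why: Williamson etherification of the phenoxide should proceed cleanly.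

Step 2
Reactants: 2 1-(benzyloxy)-3-bromo-5-fluorobenzene
Product: 3 tert-butyl 2-[3-(benzyloxy)-5-fluorophenyl]acetate
Conditions: BrZnCH2CO2t-Bu (1.3 equiv), Pd(dba)2 (2 mol%), XPhos (4 mol%), THF, 60 °C
Reagents that add atoms: (2-tert-butoxy-2-oxoethyl)zinc bromide, CC(C)(C)OC(=O)C[Zn]Br
Why: Negishi-type coupling of an aryl bromide with a Reformatsky zinc enolate is a standard route to aryl acetic esters and should leave the C–F bond untouched.

Step 3
Reactants: 3 tert-butyl 2-[3-(benzyloxy)-5-fluorophenyl]acetate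
Product: 4 tert-butyl 2-[5-(benzyloxy)-2-bromo-3-fluorophenyl]acetate
Conditions: NBS (1.05 equiv), MeCN, 0 °C to rt, dark
Reagents that add atoms: N-bromosuccinimide, O=C1CCC(=O)N1Br
Why: electrophilic aromatic bromination should go para to the benzyloxy group (the position between the side chain and fluorine), as in the para-selective bromination of 3,5-disubstituted anisoles.

Step 4
Reactants: 4 tert-butyl 2-[5-(benzyloxy)-2-bromo-3-fluorophenyl]acetate
Product: 5 2-[5-(benzyloxy)-2-bromo-3-fluorophenyl]acetic acid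
Conditions: TFA/CH2Cl2 (1:4), rt
Reagents that add atoms: none
Why: acidolysis of the tert-butyl ester (loss of 2-methylpropene) should occur under conditions that aryl benzyl ethers tolerate.

Step 5
Reactants: 5 2-[5-(benzyloxy)-2-bromo-3-fluorophenyl]acetic acid
Product: 6 pentafluorophenyl 2-[5-(benzyloxy)-2-bromo-3-fluorophenyl]acetate
Conditions: C6F5OH (1.1 equiv), EDC·HCl (1.2 equiv), DMAP (5 mol%), CH2Cl2, 0 °C to rt
Reagents that add atoms: pentafluorophenol, Oc1c(F)c(F)c(F)c(F)c1F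
Why: carbodiimide (Steglich-type) esterification should give the activated ester needed for isothiourea catalysis.

**East branch: allylic carbonate**

Step 6
Reactants: 7 3,5-bis(benzyloxy)benzaldehyde
Product: 8 ethyl (E)-3-[3,5-bis(benzyloxy)phenyl]prop-2-enoate
Conditions: (EtO)2P(O)CH2CO2Et (1.2 equiv), NaH (1.2 equiv), THF, 0 °C to rt
Reagents that add atoms: triethyl phosphonoacetate, CCOC(=O)CP(=O)(OCC)OCC
Why: Horner–Wadsworth–Emmons olefination should give the E enoate.

Step 7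
Reactants: 8 ethyl (E)-3-[3,5-bis(benzyloxy)phenyl]prop-2-enoate
Product: 9 (E)-3-[3,5-bis(benzyloxy)phenyl]prop-2-en-1-ol
Conditions: DIBAL-H (2.2 equiv), CH2Cl2, −78 °C; Rochelle salt work-up
Reagents that add atoms: none
Why: 1,2-reduction of the enoate by DIBAL-H should give the allylic alcohol without touching the alkene.

Step 8
Reactants: 9 (E)-3-[3,5-bis(benzyloxy)phenyl]prop-2-en-1-ol
Product: 10 tert-butyl (E)-3-[3,5-bis(benzyloxy)phenyl]prop-2-en-1-yl carbonate
Conditions: Boc2O (1.3 equiv), DMAP (10 mol%), MeCN, rt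
Reagents that add atoms: di-tert-butyl dicarbonate, CC(C)(C)OC(=O)OC(=O)OC(C)(C)C
Why: DMAP-catalysed acylation should give the linear allylic carbonate used as the iridium electrophile.

**East branch: oxolane**

Step 9
Reactants: 6 pentafluorophenyl 2-[5-(benzyloxy)-2-bromo-3-fluorophenyl]acetate; 10 tert-butyl (E)-3-[3,5-bis(benzyloxy)phenyl]prop-2-en-1-yl carbonate
Product: 12 (2S,3R)-2-[5-(benzyloxy)-2-bromo-3-fluorophenyl]-3-[3,5-bis(benzyloxy)phenyl]-N-methoxy-N-methylpent-4-enamide, via pentafluorophenyl pentenoate 11 (not isolated)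
Conditions: [Ir(cod)Cl]2 (2 mol%), (S,S,S)-binaphthyl bis(1-phenylethyl)phosphoramidite (4 mol%, activated with n-PrNH2), (S)-benzotetramisole (10 mol%), THF, rt; then MeNHOMe·HCl (2 equiv), i-Pr2NEt (2 equiv), rt
Reagents that add atoms: N,O-dimethylhydroxylamine hydrochloride, CNOC.Cl
Why: branched-selective iridium-catalysed allylic substitution by the C1-ammonium enolate formed from the pentafluorophenyl ester and the isothiourea (synergistic iridium/Lewis-base catalysis, precedented for aryl acetic pentafluorophenyl esters and cinnamyl carbonates) should set C3 through the iridium ligand and C2 through the isothiourea, and aminolysis of 11 then gives the Weinreb amide.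

Step 10
Reactants: 12 (2S,3R)-2-[5-(benzyloxy)-2-bromo-3-fluorophenyl]-3-[3,5-bis(benzyloxy)phenyl]-N-methoxy-N-methylpent-4-enamide
Product: 13 (2S,3R)-2-[5-(benzyloxy)-2-bromo-3-fluorophenyl]-3-[3,5-bis(benzyloxy)phenyl]-N-methoxy-N-methyl-4-oxobutanamide
Conditions: OsO4 (2 mol%), NaIO4 (4 equiv), 2,6-lutidine (2 equiv), 1,4-dioxane/H2O (3:1), rt; used crude
Reagents that add atoms: sodium periodate (oxygen source, relayed by catalytic OsO4), [Na+].[O-]I(=O)(=O)=O
Why: buffered Lemieux–Johnson cleavage of the terminal alkene should give the aldehyde without epimerising the α-aryl centre.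

Step 11
Reactants: 13 (2S,3R)-2-[5-(benzyloxy)-2-bromo-3-fluorophenyl]-3-[3,5-bis(benzyloxy)phenyl]-N-methoxy-N-methyl-4-oxobutanamide; 14 4-(benzyloxy)phenylmagnesium bromide
Product: 15 (2S,3R)-2-[5-(benzyloxy)-2-bromo-3-fluorophenyl]-1,4-bis[4-(benzyloxy)phenyl]-3-[3,5-bis(benzyloxy)phenyl]-4-hydroxybutan-1-one (mixture of C4 epimers; in equilibrium with its cyclic hemiketal)
Conditions: 14 (3 equiv), THF, −78 to 0 °C; aq. NH4Cl
Reagents that add atoms: none
Why: Grignard addition to the aldehyde and Weinreb ketone synthesis (the chelated adduct stops at the ketone) should install both 4-(benzyloxy)phenyl groups without touching C2 and C3, and the new carbinol centre is re-set in step 13.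

Step 12
Reactants: 15 (2S,3R)-2-[5-(benzyloxy)-2-bromo-3-fluorophenyl]-1,4-bis[4-(benzyloxy)phenyl]-3-[3,5-bis(benzyloxy)phenyl]-4-hydroxybutan-1-one
Product: 16 (2S,3R)-2-[5-(benzyloxy)-2-bromo-3-fluorophenyl]-1,4-bis[4-(benzyloxy)phenyl]-3-[3,5-bis(benzyloxy)phenyl]butane-1,4-diol (mixture of C1 and C4 epimers)
Conditions: NaBH4 (2 equiv), THF/MeOH (1:1), 0 °C
Reagents that add atoms: none
Why: borohydride reduction of the aryl ketone should give the 1,4-diol, whose carbinol configurations are immaterial because both centres ionise in the next step.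

Step 13
Reactants: 16 (2S,3R)-2-[5-(benzyloxy)-2-bromo-3-fluorophenyl]-1,4-bis[4-(benzyloxy)phenyl]-3-[3,5-bis(benzyloxy)phenyl]butane-1,4-diol
Product: 17 (2R,3S,4R,5S)-3-[5-(benzyloxy)-2-bromo-3-fluorophenyl]-2,5-bis[4-(benzyloxy)phenyl]-4-[3,5-bis(benzyloxy)phenyl]oxolane
Conditions: TsOH·H2O (5 mol%), CH2Cl2, 0 °C, close monitoring; Et3N quench
Reagents that add atoms: none
Why: acid-catalysed cyclodehydration through a 4-(benzyloxy)benzylic cation (5-exo capture by the other hydroxyl, reversible at C2 and C5) should place each of these aryl groups trans to its C3/C4 neighbour while the cis C3/C4 pair from step 9 is untouched, as in the cyclisations used for 2,5-diaryl oxolane lignans and in water trapping of stilbene-dimer bis-quinone methides.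

**West branch: outer dihydrobenzofuran**

Step 14
Reactants: 18 5-bromo-2-hydroxy-3-methoxybenzaldehyde
Product: 19 5-bromo-2,3-dihydroxybenzaldehyde
Conditions: BBr3 (2.5 equiv), CH2Cl2, −78 to 0 °C; H2O
Reagents that add atoms: none
Why: BBr3 cleavage of the aryl methyl ether should give the catechol so that every phenol of the route can carry a benzyl group.

Step 15
Reactants: 19 5-bromo-2,3-dihydroxybenzaldehyde; 20 4-(benzyloxy)benzyl chloride
Product: 22 3-(benzyloxy)-2-{[4-(benzyloxy)benzyl]oxy}-5-bromobenzaldehyde, via sodium phenoxide 21 (not isolated)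
Conditions: NaH (2.2 equiv), DMSO, rt; BnBr (1.0 equiv), rt; then 20 (1.2 equiv), 50 °C
Reagents that add atoms: benzyl bromide, BrCc1ccccc1
Why: in the dianion the 3-phenoxide (neither conjugated to nor chelated by the formyl group) is the more nucleophilic and should take the benzyl bromide first, after which the remaining 2-phenoxide is alkylated by the benzylic chloride (sequential Williamson etherification).

Step 16
Reactants: 22 3-(benzyloxy)-2-{[4-(benzyloxy)benzyl]oxy}-5-bromobenzaldehyde; 23 1,3-bis(benzyloxy)-5-bromobenzene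
Product: 25 [3-(benzyloxy)-2-{[4-(benzyloxy)benzyl]oxy}-5-bromophenyl][3,5-bis(benzyloxy)phenyl]methanol (racemic), via arylmagnesium bromide 24 (not isolated)
Conditions: 23, Mg, I2 (cat.), THF, 40 °C; then 22, 0 °C; aq. NH4Cl
Reagents that add atoms: none
Why: Grignard addition to the aldehyde should be much faster than any exchange at the aryl bromide.

Step 17
Reactants: 25 [3-(benzyloxy)-2-{[4-(benzyloxy)benzyl]oxy}-5-bromophenyl][3,5-bis(benzyloxy)phenyl]methanol
Product: 26 [3-(benzyloxy)-2-{[4-(benzyloxy)benzyl]oxy}-5-bromophenyl][3,5-bis(benzyloxy)phenyl]methanone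
Conditions: MnO2 (10 equiv), CH2Cl2, rt
Reagents that add atoms: none
Why: MnO2 oxidation of a diaryl carbinol to the benzophenone is reliable and leaves benzyl ethers intact.

Step 18
Reactants: 26 [3-(benzyloxy)-2-{[4-(benzyloxy)benzyl]oxy}-5-bromophenyl][3,5-bis(benzyloxy)phenyl]methanone
Product: 27 hydrazone of ketone 26 (E/Z mixture)
Conditions: N2H4·H2O (10 equiv), AcOH (cat.), EtOH, 80 °C
Reagents that add atoms: hydrazine hydrate, NN.O
Why: condensation with excess hydrazine should give the free hydrazone needed for diazo generation.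

Step 19
Reactants: 27 hydrazone of ketone 26
Product: 29 (2S,3R)-7-(benzyloxy)-2-[4-(benzyloxy)phenyl]-3-[3,5-bis(benzyloxy)phenyl]-5-bromo-2,3-dihydro-1-benzofuran (2,3-cis), via diaryldiazomethane 28 (not isolated)
Conditions: MnO2 (8 equiv), CH2Cl2, 0 °C, filtration; then Rh2(R-PTAD)4 (1 mol%), CH2Cl2, 0 °C to rt
Reagents that add atoms: none
Why: the rhodium donor/donor carbene should insert into the benzylic C–H of the neighbouring ArCH2O ether (1,5 C–H insertion, precedented for enantioselective 2,3-diaryl dihydrobenzofuran synthesis), giving the cis ring with C3 fixed by the chiral carboxylate catalyst.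

Step 20
Reactants: 29 (2S,3R)-7-(benzyloxy)-2-[4-(benzyloxy)phenyl]-3-[3,5-bis(benzyloxy)phenyl]-5-bromo-2,3-dihydro-1-benzofuran
Product: 30 (2R,3R)-7-(benzyloxy)-2-[4-(benzyloxy)phenyl]-3-[3,5-bis(benzyloxy)phenyl]-5-bromo-2,3-dihydro-1-benzofuran (2,3-trans)
Conditions: BF3·OEt2 (0.2 equiv), CH2Cl2, −20 °C; Et3N quench
Reagents that add atoms: none
Why: reversible Lewis-acid ionisation of the C2–O bond (4-(benzyloxy)benzylic cation) and re-closure should give the more stable trans isomer while C3 is untouched.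

Step 21
Reactants: 30 (2R,3R)-7-(benzyloxy)-2-[4-(benzyloxy)phenyl]-3-[3,5-bis(benzyloxy)phenyl]-5-bromo-2,3-dihydro-1-benzofuran
Product: 31 2-{[(2R,3R)-7-(benzyloxy)-2-[4-(benzyloxy)phenyl]-3-[3,5-bis(benzyloxy)phenyl]-2,3-dihydro-1-benzofuran-5-yl]methyl}-4,4,5,5-tetramethyl-1,3,2-dioxaborolane
Conditions: CH2(Bpin)2 (1.5 equiv), Pd[P(t-Bu)3]2 (5 mol%), KOH (8 M aq., 2 equiv), 1,4-dioxane, rt
Reagents that add atoms: bis[(pinacolato)boryl]methane, CC1(C)OB(CB2OC(C)(C)C(C)(C)O2)OC1(C)C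
Why: chemoselective Suzuki–Miyaura mono-coupling of the gem-diborylmethane with an aryl bromide should give the benzylboronate at room temperature.

**Union, key step and deprotection**

Step 22
Reactants: 31 benzylboronate of step 21; 17 (2R,3S,4R,5S)-3-[5-(benzyloxy)-2-bromo-3-fluorophenyl]-2,5-bis[4-(benzyloxy)phenyl]-4-[3,5-bis(benzyloxy)phenyl]oxolane
Product: 32 (2R,3R)-7-(benzyloxy)-5-{4-(benzyloxy)-2-[(2R,3S,4R,5S)-2,5-bis[4-(benzyloxy)phenyl]-4-[3,5-bis(benzyloxy)phenyl]oxolan-3-yl]-6-fluorobenzyl}-2-[4-(benzyloxy)phenyl]-3-[3,5-bis(benzyloxy)phenyl]-2,3-dihydro-1-benzofuran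
Conditions: Pd(OAc)2 (5 mol%), SPhos (10 mol%), K3PO4 (3 equiv), toluene/H2O (10:1), 90 °C
Reagents that add atoms: none
Why: sp3–sp2 Suzuki–Miyaura coupling of a primary benzylboronate with an ortho-substituted aryl bromide should give the diarylmethane, the C–F bond being inert to palladium.

Step 23
Reactants: 32 diarylmethane of step 22; 33 4-(benzyloxy)benzaldehyde
Product: 36 deca-O-benzyl derivative of the target (central dihydrobenzofuran 2S,3S), via benzylic lithium compound 34 (not isolated), via lithium alkoxide 35 (not isolated)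
Conditions: LDA (1.1 equiv), THF, −78 °C, 1 h; 33 (1.05 equiv), −78 °C, 1 h; then DMPU, −78 to 60 °C
Reagents that add atoms: none
Why: Proposed new method: LDA should remove a proton from the doubly benzylic CH2 of 32 (the most acidic C–H, further acidified by the ortho fluorine) to give 34, which adds to aldehyde 33 to form the C2–C3 bond, and lithium alkoxide 35 then displaces the ortho fluoride by addition–elimination (5-exo attack of O on the C–F carbon) to close the central dihydrofuran ring; the closest known reaction types are lateral lithiation of diarylmethanes with aldehyde trapping, intramolecular SNAr etherification of 2-(2-fluoroaryl)ethoxides, and the one-pot benzylic-anion addition/SNAr annulation of 2-fluorotoluenes with nitriles that gives indoles. C3 is set in the addition: with the oxolane C3–H lying in the arene plane next to the benzylic carbon, the aryl group on oxolane C2 covers one face of the planar carbanion and the aldehyde should approach the other. C2 is set in the same open transition state, the aldehyde aryl lying anti to the bulky fluoroarene, which gives the anti alkoxide and hence the 2,3-trans ring. The step needs benzylic deprotonation to win over lithiation ortho to fluorine and over the tertiary C3–H of the outer dihydrobenzofuran (secured by about 5 pK units of extra stabilisation, amine-mediated equilibration and the hindered nature of that C–H), and it needs the addition to stay kinetic (secured by the lithium counter-ion, one equivalent of aldehyde and a cyclisation temperature of at most 60 °C).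

Step 24
Reactants: 36 deca-O-benzyl derivative of the target
Product: 37 target
Conditions: H2 (1 atm), Pd(OH)2/C, EtOAc/MeOH (1:1), rt, stopped at full conversion
Reagents that add atoms: none
Why: hydrogenolysis of the ten aryl benzyl ethers should be faster than cleavage of the ring benzylic C–O bonds and touches no stereocentre.

**Compound list**

1 | 3-bromo-5-fluorophenol | Oc1cc(F)cc(Br)c1 | starting material
2 | 1-(benzyloxy)-3-bromo-5-fluorobenzene | Fc1cc(Br)cc(OCc2ccccc2)c1 | intermediate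
3 | tert-butyl 2-[3-(benzyloxy)-5-fluorophenyl]acetate | CC(C)(C)OC(=O)Cc1cc(F)cc(OCc2ccccc2)c1 | intermediate
4 | tert-butyl 2-[5-(benzyloxy)-2-bromo-3-fluorophenyl]acetate | CC(C)(C)OC(=O)Cc1cc(OCc2ccccc2)cc(F)c1Br | intermediate
5 | 2-[5-(benzyloxy)-2-bromo-3-fluorophenyl]acetic acid | OC(=O)Cc1cc(OCc2ccccc2)cc(F)c1Br | intermediate
6 | pentafluorophenyl 2-[5-(benzyloxy)-2-bromo-3-fluorophenyl]acetate | O=C(Cc1cc(OCc2ccccc2)cc(F)c1Br)Oc1c(F)c(F)c(F)c(F)c1F | intermediate
7 | 3,5-bis(benzyloxy)benzaldehyde | O=Cc1cc(OCc2ccccc2)cc(OCc2ccccc2)c1 | starting material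
8 | ethyl (E)-3-[3,5-bis(benzyloxy)phenyl]prop-2-enoate | CCOC(=O)/C=C/c1cc(OCc2ccccc2)cc(OCc2ccccc2)c1 | intermediate
9 | (E)-3-[3,5-bis(benzyloxy)phenyl]prop-2-en-1-ol | OC/C=C/c1cc(OCc2ccccc2)cc(OCc2ccccc2)c1 | intermediate
10 | tert-butyl (E)-3-[3,5-bis(benzyloxy)phenyl]prop-2-en-1-yl carbonate | CC(C)(C)OC(=O)OC/C=C/c1cc(OCc2ccccc2)cc(OCc2ccccc2)c1 | intermediate
11 | pentafluorophenyl (2S,3R)-2-[5-(benzyloxy)-2-bromo-3-fluorophenyl]-3-[3,5-bis(benzyloxy)phenyl]pent-4-enoate | Fc1cc(OCc6ccccc6)cc([C@@H](C(=O)Oc2c(F)c(F)c(F)c(F)c2F)[C@H](c5cc(OCc6ccccc6)cc(OCc6ccccc6)c5)C=C)c1Br | intermediate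
12 | (2S,3R)-2-[5-(benzyloxy)-2-bromo-3-fluorophenyl]-3-[3,5-bis(benzyloxy)phenyl]-N-methoxy-N-methylpent-4-enamide | Fc1cc(OCc6ccccc6)cc([C@@H](C(=O)N(C)OC)[C@H](c5cc(OCc6ccccc6)cc(OCc6ccccc6)c5)C=C)c1Br | intermediate
13 | (2S,3R)-2-[5-(benzyloxy)-2-bromo-3-fluorophenyl]-3-[3,5-bis(benzyloxy)phenyl]-N-methoxy-N-methyl-4-oxobutanamide | Fc1cc(OCc6ccccc6)cc([C@@H](C(=O)N(C)OC)[C@H](c5cc(OCc6ccccc6)cc(OCc6ccccc6)c5)C=O)c1Br | intermediate
14 | 4-(benzyloxy)phenylmagnesium bromide (THF solution) | Br[Mg]c1ccc(OCc2ccccc2)cc1 | starting material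
15 | (2S,3R)-2-[5-(benzyloxy)-2-bromo-3-fluorophenyl]-1,4-bis[4-(benzyloxy)phenyl]-3-[3,5-bis(benzyloxy)phenyl]-4-hydroxybutan-1-one, C4 epimers | Fc1cc(OCc6ccccc6)cc([C@@H](C(=O)c4ccc(OCc6ccccc6)cc4)[C@H](c5cc(OCc6ccccc6)cc(OCc6ccccc6)c5)C(O)c4ccc(OCc6ccccc6)cc4)c1Br | intermediate
16 | (2S,3R)-2-[5-(benzyloxy)-2-bromo-3-fluorophenyl]-1,4-bis[4-(benzyloxy)phenyl]-3-[3,5-bis(benzyloxy)phenyl]butane-1,4-diol, C1/C4 epimers | Fc1cc(OCc6ccccc6)cc([C@@H](C(O)c4ccc(OCc6ccccc6)cc4)[C@H](c5cc(OCc6ccccc6)cc(OCc6ccccc6)c5)C(O)c4ccc(OCc6ccccc6)cc4)c1Br | intermediate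
17 | (2R,3S,4R,5S)-3-[5-(benzyloxy)-2-bromo-3-fluorophenyl]-2,5-bis[4-(benzyloxy)phenyl]-4-[3,5-bis(benzyloxy)phenyl]oxolane | Fc1cc(OCc6ccccc6)cc([C@@H]4[C@H](c5cc(OCc6ccccc6)cc(OCc6ccccc6)c5)[C@@H](c5ccc(OCc6ccccc6)cc5)O[C@H]4c4ccc(OCc6ccccc6)cc4)c1Br | intermediate
18 | 5-bromo-2-hydroxy-3-methoxybenzaldehyde | COc1cc(Br)cc(C=O)c1O | starting material
19 | 5-bromo-2,3-dihydroxybenzaldehyde | O=Cc1cc(Br)cc(O)c1O | intermediate
20 | 4-(benzyloxy)benzyl chloride | ClCc1ccc(OCc2ccccc2)cc1 | starting material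
21 | sodium 2-(benzyloxy)-4-bromo-6-formylphenolate | [Na+].[O-]c1c(C=O)cc(Br)cc1OCc1ccccc1 | intermediate
22 | 3-(benzyloxy)-2-{[4-(benzyloxy)benzyl]oxy}-5-bromobenzaldehyde | O=Cc1cc(Br)cc(OCc2ccccc2)c1OCc1ccc(OCc2ccccc2)cc1 | intermediate
23 | 1,3-bis(benzyloxy)-5-bromobenzene | Brc1cc(OCc2ccccc2)cc(OCc2ccccc2)c1 | starting material
24 | 3,5-bis(benzyloxy)phenylmagnesium bromide | Br[Mg]c1cc(OCc2ccccc2)cc(OCc2ccccc2)c1 | intermediate
25 | [3-(benzyloxy)-2-{[4-(benzyloxy)benzyl]oxy}-5-bromophenyl][3,5-bis(benzyloxy)phenyl]methanol, racemic | OC(c1cc(Br)cc(OCc2ccccc2)c1OCc1ccc(OCc2ccccc2)cc1)c1cc(OCc2ccccc2)cc(OCc2ccccc2)c1 | intermediate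
26 | [3-(benzyloxy)-2-{[4-(benzyloxy)benzyl]oxy}-5-bromophenyl][3,5-bis(benzyloxy)phenyl]methanone | O=C(c1cc(Br)cc(OCc2ccccc2)c1OCc1ccc(OCc2ccccc2)cc1)c1cc(OCc2ccccc2)cc(OCc2ccccc2)c1 | intermediate
27 | hydrazone of 26 (E/Z mixture) | NN=C(c1cc(Br)cc(OCc2ccccc2)c1OCc1ccc(OCc2ccccc2)cc1)c1cc(OCc2ccccc2)cc(OCc2ccccc2)c1 | intermediate
28 | [3-(benzyloxy)-2-{[4-(benzyloxy)benzyl]oxy}-5-bromophenyl][3,5-bis(benzyloxy)phenyl]diazomethane | [N-]=[N+]=C(c1cc(Br)cc(OCc2ccccc2)c1OCc1ccc(OCc2ccccc2)cc1)c1cc(OCc2ccccc2)cc(OCc2ccccc2)c1 | intermediate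
29 | (2S,3R)-7-(benzyloxy)-2-[4-(benzyloxy)phenyl]-3-[3,5-bis(benzyloxy)phenyl]-5-bromo-2,3-dihydro-1-benzofuran (cis) | Brc2cc(OCc6ccccc6)c3c(c2)[C@@H](c2cc(OCc6ccccc6)cc(OCc6ccccc6)c2)[C@@H](c2ccc(OCc6ccccc6)cc2)O3 | intermediate
30 | (2R,3R)-7-(benzyloxy)-2-[4-(benzyloxy)phenyl]-3-[3,5-bis(benzyloxy)phenyl]-5-bromo-2,3-dihydro-1-benzofuran (trans) | Brc2cc(OCc6ccccc6)c3c(c2)[C@@H](c2cc(OCc6ccccc6)cc(OCc6ccccc6)c2)[C@H](c2ccc(OCc6ccccc6)cc2)O3 | intermediate
31 | 2-{[(2R,3R)-7-(benzyloxy)-2-[4-(benzyloxy)phenyl]-3-[3,5-bis(benzyloxy)phenyl]-2,3-dihydro-1-benzofuran-5-yl]methyl}-4,4,5,5-tetramethyl-1,3,2-dioxaborolane | CC1(C)OB(Cc2cc(OCc6ccccc6)c3c(c2)[C@@H](c2cc(OCc6ccccc6)cc(OCc6ccccc6)c2)[C@H](c2ccc(OCc6ccccc6)cc2)O3)OC1(C)C | intermediate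
32 | diarylmethane: (2R,3R)-dihydrobenzofuran-5-yl–CH2–[4-(benzyloxy)-6-fluoro-2-((2R,3S,4R,5S)-oxolan-3-yl)phenyl], all phenols benzylated | Fc1cc(OCc6ccccc6)cc([C@@H]4[C@H](c5cc(OCc6ccccc6)cc(OCc6ccccc6)c5)[C@@H](c5ccc(OCc6ccccc6)cc5)O[C@H]4c4ccc(OCc6ccccc6)cc4)c1Cc2cc(OCc6ccccc6)c3c(c2)[C@@H](c2cc(OCc6ccccc6)cc(OCc6ccccc6)c2)[C@H](c2ccc(OCc6ccccc6)cc2)O3 | intermediate
33 | 4-(benzyloxy)benzaldehyde | O=Cc1ccc(OCc2ccccc2)cc1 | starting material
34 | benzylic lithium compound from 32 (lithium on the diarylmethane carbon) | Fc1cc(OCc6ccccc6)cc([C@@H]4[C@H](c5cc(OCc6ccccc6)cc(OCc6ccccc6)c5)[C@@H](c5ccc(OCc6ccccc6)cc5)O[C@H]4c4ccc(OCc6ccccc6)cc4)c1C([Li])c2cc(OCc6ccccc6)c3c(c2)[C@@H](c2cc(OCc6ccccc6)cc(OCc6ccccc6)c2)[C@H](c2ccc(OCc6ccccc6)cc2)O3 | intermediate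
35 | lithium (1S,2S)-1-[4-(benzyloxy)phenyl]-2-(fluoroaryl)-2-(dihydrobenzofuran-5-yl)ethoxide | Fc1cc(OCc6ccccc6)cc([C@@H]4[C@H](c5cc(OCc6ccccc6)cc(OCc6ccccc6)c5)[C@@H](c5ccc(OCc6ccccc6)cc5)O[C@H]4c4ccc(OCc6ccccc6)cc4)c1[C@@H]([C@H](O[Li])c7ccc(OCc6ccccc6)cc7)c2cc(OCc6ccccc6)c3c(c2)[C@@H](c2cc(OCc6ccccc6)cc(OCc6ccccc6)c2)[C@H](c2ccc(OCc6ccccc6)cc2)O3 | intermediate
36 | deca-O-benzyl derivative of the target (central dihydrobenzofuran 2S,3S; oxolane 2R,3S,4R,5S; outer dihydrobenzofuran 2R,3R) | O(Cc6ccccc6)c1ccc([C@H]2Oc3cc(OCc6ccccc6)cc([C@@H]4[C@H](c5cc(OCc6ccccc6)cc(OCc6ccccc6)c5)[C@@H](c5ccc(OCc6ccccc6)cc5)O[C@H]4c4ccc(OCc6ccccc6)cc4)c3[C@@H]2c2cc(OCc6ccccc6)c3c(c2)[C@@H](c2cc(OCc6ccccc6)cc(OCc6ccccc6)c2)[C@H](c2ccc(OCc6ccccc6)cc2)O3)cc1 | intermediate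
37 | target | Oc1ccc([C@H]2Oc3cc(O)cc([C@@H]4[C@H](c5cc(O)cc(O)c5)[C@@H](c5ccc(O)cc5)O[C@H]4c4ccc(O)cc4)c3[C@@H]2c2cc(O)c3c(c2)[C@@H](c2cc(O)cc(O)c2)[C@H](c2ccc(O)cc2)O3)cc1 | target

**Step count**

Total: 24 steps. Longest linear sequence: 13 steps (steps 1–5, 9–13, 22–24).

**Three steps most likely to fail**

1. Step 23 (proposed new method). What may go wrong: lithiation ortho to fluorine or at C3–H of the outer dihydrobenzofuran (followed by ring opening) instead of at the benzylic CH2; poor facial selectivity in the aldehyde addition; retro-addition or sluggish fluoride displacement on warming. Fallback with known chemistry, setting out from 32 and coming back at 36: the addition is run alone (LDA, THF, −78 °C, then 33, cold AcOH quench) and the diastereomers are separated to give the anti alcohol (1S,2S)-1-[4-(benzyloxy)phenyl]-2,2-diarylethanol F1. If the wrong carbinol epimer prevails, the alcohol mixture is oxidised with Dess–Martin periodinane to the 1-[4-(benzyloxy)phenyl]-2,2-diarylethanone F2 and reduced with BH3·SMe2 and the appropriate enantiomer of the 2-methyl-CBS-oxazaborolidine, so that the carbinol centre is set by the reagent, and F1 is again isolated. F1 is then cyclised in a separate intramolecular SNAr etherification (KHMDS, 18-crown-6, THF, 0 to 40 °C) to give 36.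

2. Step 13. What may go wrong: Friedel–Crafts capture of the benzylic cation by the neighbouring bis(benzyloxy)phenyl ring (indane formation, irreversible), or incomplete equilibration at C2/C5.

3. Step 24. What may go wrong: over-reduction, that is hydrogenolysis of the benzylic C–O bonds of the oxolane or of the two dihydrobenzofurans, or stalling before all ten ethers are cleaved. Fallback, setting out from 36 and coming back at 37: Lewis-acid debenzylation without hydrogen, BCl3 (excess) with pentamethylbenzene as cation scavenger, CH2Cl2, −78 °C, cold methanol quench. It makes no new isolated compound.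

**Further compounds**

F1 | step 23 | (1S,2S)-1-[4-(benzyloxy)phenyl]-2-[4-(benzyloxy)-6-fluoro-2-(oxolan-3-yl)phenyl]-2-(dihydrobenzofuran-5-yl)ethan-1-ol (protonated form of 35) | Fc1cc(OCc6ccccc6)cc([C@@H]4[C@H](c5cc(OCc6ccccc6)cc(OCc6ccccc6)c5)[C@@H](c5ccc(OCc6ccccc6)cc5)O[C@H]4c4ccc(OCc6ccccc6)cc4)c1[C@@H]([C@H](O)c7ccc(OCc6ccccc6)cc7)c2cc(OCc6ccccc6)c3c(c2)[C@@H](c2cc(OCc6ccccc6)cc(OCc6ccccc6)c2)[C@H](c2ccc(OCc6ccccc6)cc2)O3
F2 | step 23 | 1-[4-(benzyloxy)phenyl]-2,2-diarylethanone corresponding to F1 (C2 epimers) | Fc1cc(OCc6ccccc6)cc([C@@H]4[C@H](c5cc(OCc6ccccc6)cc(OCc6ccccc6)c5)[C@@H](c5ccc(OCc6ccccc6)cc5)O[C@H]4c4ccc(OCc6ccccc6)cc4)c1C(C(=O)c7ccc(OCc6ccccc6)cc7)c2cc(OCc6ccccc6)c3c(c2)[C@@H](c2cc(OCc6ccccc6)cc(OCc6ccccc6)c2)[C@H](c2ccc(OCc6ccccc6)cc2)O3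
F0 | step 24 | none | none
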